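**Retrosynthetic overview**
1. The C8 epoxyangelate is cut back to an (8S)-alcohol plus (2S,3S)-epoxyangelic acid (esterification with inversion); the 1,10-oxirane comes from a late peracid epoxidation and the C3 hydroxyl is carried as a silyl ether.
2. Key disconnection C7–C11: the whole α-methylene-γ-butyrolactone is annulated in one flask onto a ten-membered cis-7,8-epoxy-6-ol. An O6-tethered phosphonoacetate opens the oxirane at C7 (5-exo), and the resulting phosphonate anion is methylenated with formaldehyde.
3. Enabling feature: C7 lies between two oxygen-bearing ring carbons (C6, lactone oxygen; C8, ester oxygen). The array O6–C6–C7–C8–O8 is therefore a 2,3-epoxy alcohol retron whose O6 acyl tether reaches C7 through a five-membered ring, and the exocyclic C11=C13 is a Horner–Wadsworth–Emmons retron.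
4. The ten-membered carbocycle (1(10)E,4Z) is made from a six-membered ring by four-carbon ring expansion: anionic oxy-Cope rearrangement of a 1,2-dialkenylcyclohexenol derived from (S)-carvone, which also supplies the C3 centre.
5. Ring order: cyclohexene (chiral pool) → cyclodecadienone (oxy-Cope) → 7,8-oxirane → γ-lactone (key step) → 1,10-oxirane.

Key step: step 13

Remark: ring carbons of the ten-membered compounds carry germacrane numbers (C1–C10, methyl C14 on C10, methyl C15 on C4; C11–C13 are the lactone carbons).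
Assumption: the dehydrogenation in step 9 is taken to give the cis (7Z) enone, the geometry expected for a ten-membered ring that already holds one E-alkene; the route is written for that isomer.

**Route**

Step 1
Reactants: 1 methyl angelate
Product: 2 (2Z)-2-methylbut-2-en-1-ol
Conditions: i-Bu2AlH (2.2 equiv), CH2Cl2, −78 °C; aqueous potassium sodium tartrate work-up
Reagents that add atoms: none
Why: 1,2-Reduction of the unsaturated ester with DIBAL-H at low temperature should give the allylic alcohol without isomerising the (Z)-trisubstituted alkene.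

Step 2
Reactants: 2 (2Z)-2-methylbut-2-en-1-ol
Product: 3 [(2R,3S)-2,3-dimethyloxiran-2-yl]methanol
Conditions: Ti(OiPr)4 (10 mol %), D-(−)-diisopropyl tartrate (12 mol %), t-BuOOH, 4 Å molecular sieves, CH2Cl2, −20 °C
Reagents that add atoms: tert-butyl hydroperoxide, CC(C)(C)OO
Why: Sharpless asymmetric epoxidation: the D-(−)-tartrate titanium peroxide complex should deliver oxygen suprafacially to the alkene face that gives the (2R,3S)-oxirane, so both side-chain stereocentres are set by the reagent and the two methyl groups stay trans.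

Step 3
Reactants: 3 [(2R,3S)-2,3-dimethyloxiran-2-yl]methanol
Product: 4 (2S,3S)-2,3-dimethyloxirane-2-carboxylic acid
Conditions: RuCl3·xH2O (2 mol %), NaIO4 (3 equiv), MeCN/EtOAc/H2O, 0 °C → rt
Reagents that add atoms: sodium periodate, [Na+].[O-]I(=O)(=O)=O; water, O
Why: Ruthenium tetroxide-catalysed oxidation of the primary epoxy alcohol through the aldehyde hydrate should give the glycidic acid with both stereocentres untouched (the C2 descriptor changes from R to S by priority only).

Step 4
Reactants: 5 (S)-(+)-carvone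
Product: 6 (1S,5S)-2-methyl-5-(prop-1-en-2-yl)cyclohex-2-en-1-ol
Conditions: NaBH4, CeCl3·7H2O, MeOH, 0 °C
Reagents that add atoms: none
Why: Luche reduction: 1,2-hydride delivery along the axial trajectory of the half-chair with equatorial isopropenyl should give cis-carveol, which sets the future C3 carbinol centre as S.

Step 5
Reactants: 6 (1S,5S)-2-methyl-5-(prop-1-en-2-yl)cyclohex-2-en-1-ol
Product: 7 tert-butyldimethylsilyl ether of 6
Conditions: TBSCl, imidazole, DMF, rt
Reagents that add atoms: tert-butyldimethylsilyl chloride, CC(C)(C)[Si](C)(C)Cl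
Why: Standard silylation of the secondary allylic alcohol gives a protecting group that should survive the strong base, oxidant, hydride and phosphine steps ahead.

Step 6
Reactants: 7 tert-butyldimethylsilyl ether of 6
Product: 8 (4S,6S)-4-[(tert-butyldimethylsilyl)oxy]-3-methyl-6-(prop-1-en-2-yl)cyclohex-2-en-1-one
Conditions: Rh2(cap)4 [dirhodium tetrakis(caprolactamate)] (1 mol %), t-BuOOH (5 equiv), K2CO3 (0.5 equiv), CH2Cl2, rt
Reagents that add atoms: tert-butyl hydroperoxide, CC(C)(C)OO
Why: Allylic C–H oxidation by a tert-butylperoxy radical chain should occur at the only allylic ring methylene, next to the CH terminus of the trisubstituted alkene (as in 7-oxidation of Δ5-steroids), and give the γ-silyloxy enone; the centre next to the new carbonyl is destroyed in step 8, so its epimerisation would be harmless.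

Step 7
Reactants: 8 (4S,6S)-4-[(tert-butyldimethylsilyl)oxy]-3-methyl-6-(prop-1-en-2-yl)cyclohex-2-en-1-one
Product: 9 (1S,4S,6S)-4-[(tert-butyldimethylsilyl)oxy]-1-ethenyl-3-methyl-6-(prop-1-en-2-yl)cyclohex-2-en-1-ol
Conditions: CH2=CHMgBr, anhydrous CeCl3, THF, −78 °C
Reagents that add atoms: vinylmagnesium bromide, C=C[Mg]Br
Why: 1,2-Addition of the vinylcerium reagent (which suppresses enolisation and conjugate addition) should occur anti to both the isopropenyl and silyloxy groups and give the trans-1,2-dialkenyl carbinol; this carbinol centre is lost in step 8.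

Step 8
Reactants: 9 (1S,4S,6S)-4-[(tert-butyldimethylsilyl)oxy]-1-ethenyl-3-methyl-6-(prop-1-en-2-yl)cyclohex-2-en-1-ol
Product: 12 (3S)-3-[(tert-butyldimethylsilyl)oxy]-6-[(trimethylsilyl)oxy]-11,12,13-trinorgermacra-1(10)E,4Z,6Z-triene, via potassium alkoxide 10 (not isolated), via potassium enolate 11 (not isolated)
Conditions: KH, 18-crown-6, THF, 0 °C → rt; then Me3SiCl/Et3N, −78 °C
Reagents that add atoms: chlorotrimethylsilane, C[Si](C)(C)Cl
Why: Anionic oxy-Cope rearrangement: the alkoxide should rearrange [3,3] through a chair transition state with both alkenyl groups equatorial, expanding the six-membered ring by four carbons to the ten-membered enolate with a new (1(10)E)-alkene and the former ring alkene as (4Z); O-silylation then fixes the regiodefined enolate.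

Step 9
Reactants: 12 (3S)-3-[(tert-butyldimethylsilyl)oxy]-6-[(trimethylsilyl)oxy]-11,12,13-trinorgermacra-1(10)E,4Z,6Z-triene
Product: 13 (3S)-3-[(tert-butyldimethylsilyl)oxy]-11,12,13-trinorgermacra-1(10)E,4Z,7Z-trien-6-one
Conditions: Pd(OAc)2 (1.05 equiv), MeCN, rt
Reagents that add atoms: none
Why: Saegusa–Ito oxidation: the C7-bound divalent palladium enolate should undergo syn β-hydride elimination from C8 (the only carbon with β-hydrogens), releasing zerovalent palladium; the gauche C6–C7–C8–C9 segment left by the chair rearrangement should lead to the cis (7Z) enone.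

Step 10
Reactants: 13 (3S)-3-[(tert-butyldimethylsilyl)oxy]-11,12,13-trinorgermacra-1(10)E,4Z,7Z-trien-6-one
Product: 14 (3S,7S,8S)-3-[(tert-butyldimethylsilyl)oxy]-7,8-epoxy-11,12,13-trinorgermacra-1(10)E,4Z-dien-6-one
Conditions: t-BuOOH, DBU, CH2Cl2, 0 °C
Reagents that add atoms: tert-butyl hydroperoxide, CC(C)(C)OO
Why: Weitz–Scheffer nucleophilic epoxidation: the peroxide anion should add only to the unhindered disubstituted enone terminus C8 (C4 is β,β-disubstituted and C1=C10 is not electrophilic), from the outward face of the cis-enone in the conformer with the C3 silyloxy group pseudo-equatorial, and the ring should keep the cis geometry on closure.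

Step 11
Reactants: 14 (3S,7S,8S)-3-[(tert-butyldimethylsilyl)oxy]-7,8-epoxy-11,12,13-trinorgermacra-1(10)E,4Z-dien-6-one
Product: 15 (3S,6R,7R,8S)-3-[(tert-butyldimethylsilyl)oxy]-7,8-epoxy-11,12,13-trinorgermacra-1(10)E,4Z-dien-6-ol
Conditions: Zn(BH4)2, Et2O, −20 °C
Reagents that add atoms: none
Why: Chelation-controlled 1,2-reduction of the α,β-epoxy ketone: zinc bridges the carbonyl and oxirane oxygens and hydride should attack the carbonyl face away from C8, giving the erythro (anti) epoxy alcohol and setting C6 as R.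

Step 12
Reactants: 15 (3S,6R,7R,8S)-3-[(tert-butyldimethylsilyl)oxy]-7,8-epoxy-11,12,13-trinorgermacra-1(10)E,4Z-dien-6-ol; 16 2-(diethoxyphosphoryl)acetic acid
Product: 17 (3S,6R,7S,8S)-3-[(tert-butyldimethylsilyl)oxy]-7,8-epoxy-11,12,13-trinorgermacra-1(10)E,4Z-dien-6-yl 2-(diethoxyphosphoryl)acetate
Conditions: DCC, DMAP (10 mol %), CH2Cl2, 0 °C → rt
Reagents that add atoms: none
Why: Steglich esterification with retention at C6 should install the C11–C12 unit on O6 without touching the oxirane (the C7 descriptor changes by priority only).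

Step 13
Reactants: 17 (3S,6R,7S,8S)-3-[(tert-butyldimethylsilyl)oxy]-7,8-epoxy-11,12,13-trinorgermacra-1(10)E,4Z-dien-6-yl 2-(diethoxyphosphoryl)acetate
Product: 20 (3S,6R,7R,8S)-3-[(tert-butyldimethylsilyl)oxy]-8-hydroxygermacra-1(10)E,4Z,11(13)-trien-12,6-olide, via lithium phosphonoacetate enolate 18 (not isolated), via lithiated phosphono lactone 19 (not isolated)
Conditions: LiN(SiMe3)2 (1.05 equiv), LiCl (2 equiv), THF, −78 → 40 °C; then (CH2O)n, 0 °C → rt
Reagents that add atoms: formaldehyde (from paraformaldehyde), C=O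
Why: Proposed new method: deprotonation gives the phosphonate-stabilised ester enolate 18, whose α-carbon C11 should attack C7 of the lithium-activated cis-oxirane from the rear in a 5-exo-tet closure (new ring C11–C12–O6–C6–C7), the oxirane oxygen staying on C8. Proton transfer from the acidic C11–H to the new C8 alkoxide then gives the phosphonate anion 19, which is olefinated in the same flask with formaldehyde (Horner–Wadsworth–Emmons) to the exocyclic C11=C13 methylene. The closest known reactions are the intermolecular opening of epoxides by phosphonoacetate anions (first stage of the Wadsworth–Emmons cyclopropanation), the base-mediated 5-exo cyclisation of 2,3-epoxy alcohol carbamates at the proximal carbon, epoxynitrile cyclisations and the methylenation of α-phosphono lactones. C7 is set by SN2 inversion, so the erythro epoxy ester should give only the trans-fused lactone (H6 and H7 anti); C6 and C8 are not touched, and C8 emerges as the free (8S)-alcohol. The step needs proximal attack at C7 (5-exo) and not distal attack at C8 (6-endo), which the short two-atom tether and the rear-side alignment available only at C7 in the erythro isomer should secure. It must also outrun phosphoryl transfer to the C8 alkoxide with cyclopropane formation, which fast C–H to O proton transfer and immediate trapping with formaldehyde below 45 °C should secure.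

Step 14
Reactants: 20 (3S,6R,7R,8S)-3-[(tert-butyldimethylsilyl)oxy]-8-hydroxygermacra-1(10)E,4Z,11(13)-trien-12,6-olide; 4 (2S,3S)-2,3-dimethyloxirane-2-carboxylic acid
Product: 21 (3S,6R,7R,8R)-3-[(tert-butyldimethylsilyl)oxy]-8-{[(2S,3S)-2,3-dimethyloxiran-2-yl]carbonyloxy}germacra-1(10)E,4Z,11(13)-trien-12,6-olide
Conditions: PPh3, DIAD (betaine preformed), toluene, 0 °C → rt
Reagents that add atoms: none
Why: Mitsunobu esterification: the C8 alkoxyphosphonium ion should be displaced by the carboxylate of the glycidic acid with SN2 inversion, turning the (8S)-alcohol left by the oxirane into the (8R)-ester of the target; preforming the betaine keeps free phosphine away from the methylene lactone.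

Step 15
Reactants: 21 (3S,6R,7R,8R)-3-[(tert-butyldimethylsilyl)oxy]-8-{[(2S,3S)-2,3-dimethyloxiran-2-yl]carbonyloxy}germacra-1(10)E,4Z,11(13)-trien-12,6-olide
Product: 22 (1R,3S,6R,7R,8R,10R)-1,10-epoxy-3-[(tert-butyldimethylsilyl)oxy]-8-{[(2S,3S)-2,3-dimethyloxiran-2-yl]carbonyloxy}germacra-4Z,11(13)-dien-12,6-olide
Conditions: mCPBA, NaHCO3, CH2Cl2, 0 °C
Reagents that add atoms: mCPBA, OOC(=O)c1cccc(Cl)c1
Why: Prilezhaev epoxidation: the peracid should attack the most electron-rich alkene, C1=C10 (C4=C5 is deactivated by two allylic oxygens and C11=C13 is electron-poor), stereospecifically syn from the exposed outer face of the (E)-alkene, giving the trans (1R,10R)-oxirane.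

Step 16
Reactants: 22 (1R,3S,6R,7R,8R,10R)-1,10-epoxy-3-[(tert-butyldimethylsilyl)oxy]-8-{[(2S,3S)-2,3-dimethyloxiran-2-yl]carbonyloxy}germacra-4Z,11(13)-dien-12,6-olide
Product: 23 CNP0268255.2
Conditions: HF·pyridine, excess pyridine, THF, 0 °C
Reagents that add atoms: none
Why: Buffered fluoride desilylation should free the C3 alcohol without opening either oxirane, adding to the methylene lactone or moving the C8 acyl group.

**Compound list**
1 | methyl angelate, methyl (2Z)-2-methylbut-2-enoate | C/C=C(/C)C(=O)OC | starting material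
2 | (2Z)-2-methylbut-2-en-1-ol | C/C=C(/C)CO | intermediate
3 | [(2R,3S)-2,3-dimethyloxiran-2-yl]methanol | OC[C@@]1(C)O[C@H]1C | intermediate
4 | (2S,3S)-2,3-dimethyloxirane-2-carboxylic acid (epoxyangelic acid) | OC(=O)[C@@]1(C)O[C@H]1C | intermediate
5 | (S)-(+)-carvone | CC1=CC[C@@H](CC1=O)C(C)=C | starting material
6 | (1S,5S)-2-methyl-5-(prop-1-en-2-yl)cyclohex-2-en-1-ol (cis-carveol) | CC1=CC[C@@H](C[C@@H]1O)C(C)=C | intermediate
7 | tert-butyldimethylsilyl ether of 6 | CC1=CC[C@@H](C[C@@H]1O[Si](C)(C)C(C)(C)C)C(C)=C | intermediate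
8 | (4S,6S)-4-[(tert-butyldimethylsilyl)oxy]-3-methyl-6-(prop-1-en-2-yl)cyclohex-2-en-1-one | O=C1C=C(C)[C@@H](O[Si](C)(C)C(C)(C)C)C[C@H]1C(C)=C | intermediate
9 | (1S,4S,6S)-4-[(tert-butyldimethylsilyl)oxy]-1-ethenyl-3-methyl-6-(prop-1-en-2-yl)cyclohex-2-en-1-ol (vinyl trans to isopropenyl) | C=C[C@]1(O)C=C(C)[C@@H](O[Si](C)(C)C(C)(C)C)C[C@H]1C(C)=C | intermediate
10 | potassium alkoxide of 9 | C=C[C@]1([O-])C=C(C)[C@@H](O[Si](C)(C)C(C)(C)C)C[C@H]1C(C)=C.[K+] | intermediate
11 | potassium enolate of the ring-expanded ten-membered ketone (C5 and C8 trans on C6=C7) | C1/C(C)=C/C[C@H](O[Si](C)(C)C(C)(C)C)/C(C)=C\C([O-])=C\C1.[K+] | intermediate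
12 | (3S)-3-[(tert-butyldimethylsilyl)oxy]-6-[(trimethylsilyl)oxy]-11,12,13-trinorgermacra-1(10)E,4Z,6Z-triene | C1/C(C)=C/C[C@H](O[Si](C)(C)C(C)(C)C)/C(C)=C\C(O[Si](C)(C)C)=C\C1 | intermediate
13 | (3S)-3-[(tert-butyldimethylsilyl)oxy]-11,12,13-trinorgermacra-1(10)E,4Z,7Z-trien-6-one | [C@@H]1(O[Si](C)(C)C(C)(C)C)/C(C)=C\C(=O)/C=C\C/C(C)=C/C1 | intermediate
14 | (3S,7S,8S)-3-[(tert-butyldimethylsilyl)oxy]-7,8-epoxy-11,12,13-trinorgermacra-1(10)E,4Z-dien-6-one (cis-oxirane) | [C@@H]1(O[Si](C)(C)C(C)(C)C)/C(C)=C\C(=O)[C@H]2O[C@H]2C/C(C)=C/C1 | intermediate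
15 | (3S,6R,7R,8S)-3-[(tert-butyldimethylsilyl)oxy]-7,8-epoxy-11,12,13-trinorgermacra-1(10)E,4Z-dien-6-ol (erythro) | [C@@H]1(O[Si](C)(C)C(C)(C)C)/C(C)=C\[C@@H](O)[C@H]2O[C@H]2C/C(C)=C/C1 | intermediate
16 | 2-(diethoxyphosphoryl)acetic acid | CCOP(=O)(OCC)CC(=O)O | starting material
17 | (3S,6R,7S,8S)-3-[(tert-butyldimethylsilyl)oxy]-7,8-epoxy-11,12,13-trinorgermacra-1(10)E,4Z-dien-6-yl 2-(diethoxyphosphoryl)acetate | [C@@H]1(O[Si](C)(C)C(C)(C)C)/C(C)=C\[C@@H](OC(=O)CP(=O)(OCC)OCC)[C@H]2O[C@H]2C/C(C)=C/C1 | intermediate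
18 | lithium enolate of 17 (carbanion at C11) | [C@@H]1(O[Si](C)(C)C(C)(C)C)/C(C)=C\[C@@H](OC(=O)[CH-]P(=O)(OCC)OCC)[C@H]2O[C@H]2C/C(C)=C/C1.[Li+] | intermediate
19 | lithiated 11-(diethoxyphosphoryl) lactone with free (8S)-hydroxyl | CCOP(=O)(OCC)[C-]1C(=O)O[C@@H]2/C=C(/C)[C@@H](O[Si](C)(C)C(C)(C)C)C/C=C(\C)/C[C@H](O)[C@@H]12.[Li+] | intermediate
20 | (3S,6R,7R,8S)-3-[(tert-butyldimethylsilyl)oxy]-8-hydroxygermacra-1(10)E,4Z,11(13)-trien-12,6-olide | C=C1C(=O)O[C@@H]2/C=C(/C)[C@@H](O[Si](C)(C)C(C)(C)C)C/C=C(\C)/C[C@H](O)[C@@H]12 | intermediate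
21 | (3S,6R,7R,8R)-3-[(tert-butyldimethylsilyl)oxy]-8-{[(2S,3S)-2,3-dimethyloxiran-2-yl]carbonyloxy}germacra-1(10)E,4Z,11(13)-trien-12,6-olide | C=C1C(=O)O[C@@H]2/C=C(/C)[C@@H](O[Si](C)(C)C(C)(C)C)C/C=C(\C)/C[C@@H](OC(=O)[C@@]3(C)O[C@H]3C)[C@@H]12 | intermediate
22 | (1R,3S,6R,7R,8R,10R)-1,10-epoxy-3-[(tert-butyldimethylsilyl)oxy]-8-{[(2S,3S)-2,3-dimethyloxiran-2-yl]carbonyloxy}germacra-4Z,11(13)-dien-12,6-olide | C=C1C(=O)O[C@@H]2/C=C(/C)[C@@H](O[Si](C)(C)C(C)(C)C)C[C@H]3O[C@]3(C)C[C@@H](OC(=O)[C@@]3(C)O[C@H]3C)[C@@H]12 | intermediate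
23 | CNP0268255.2, (1R,3S,6R,7R,8R,10R)-1,10-epoxy-3-hydroxy-8-{[(2S,3S)-2,3-dimethyloxiran-2-yl]carbonyloxy}germacra-4Z,11(13)-dien-12,6-olide | C=C1C(=O)O[C@@H]2/C=C(/C)[C@@H](O)C[C@H]3O[C@]3(C)C[C@@H](OC(=O)[C@@]3(C)O[C@H]3C)[C@@H]12 | target

**Step count and risks**

Total step count: 16. Longest linear sequence: 13 steps (steps 4 to 16); steps 1 to 3 make the side-chain acid.

Steps most likely to fail:

Step 13 (proposed new method). The stabilised carbanion may be too weak a nucleophile to open the oxirane, distal 6-endo attack may compete, or phosphoryl transfer to the C8 alkoxide may lead on to a cyclopropane. The fallback uses known radical chemistry, sets out from 15 and returns at 21. Compound 15 is O-alkylated (propargyl bromide, Ag2O, CH2Cl2) to the 6-O-propargyl ether of 15 F1. Cp2TiCl (from Cp2TiCl2 and Zn, THF, rt) should open the oxirane bound to trivalent titanium at C7, the carbon next to the ether-bearing carbon. The C7 radical then closes 5-exo-dig onto the alkyne, again forming the C7–C11 bond by ring closure with trans ring fusion, and gives the 12-deoxo analogue of 20 F2 with the (8S)-hydroxyl. Mitsunobu esterification with 4 gives the 12-deoxo analogue of 21 F3, and allylic oxidation of the ring O–CH2 group with CrO3·2C5H5N in CH2Cl2 gives 21.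

Step 10. The process at risk is facial selection on the cis-enone (attack from the other ring face) and, to a lesser degree, bond rotation in the peroxy enolate before closure. The fallback replaces substrate control by catalyst control: amine-salt (iminium) catalysed asymmetric epoxidation of 13 with aqueous H2O2 and a 9-amino-9-deoxy-epi-cinchona alkaloid trifluoroacetate, the pseudo-enantiomer being chosen to match. It sets out from 13 and returns at 14 and makes no new compound (entry F0).

Step 14. Elimination of the activated C8 oxyphosphonium group, or failure of the hindered α,α-disubstituted carboxylate to displace it, may prevent the inversion. The fallback separates activation from displacement: 20 is converted (Tf2O, pyridine, CH2Cl2, −40 °C) into the C8 trifluoromethanesulfonate of 20 F4, which is displaced with inversion by the cesium salt of 4 (4, Cs2CO3; 18-crown-6, toluene, rt), returning at 21.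

Further compounds
F1 | step 13 | 6-O-propargyl ether of 15 | [C@@H]1(O[Si](C)(C)C(C)(C)C)/C(C)=C\[C@@H](OCC#C)[C@H]2O[C@H]2C/C(C)=C/C1
F2 | step 13 | 12-deoxo analogue of 20 (3-methylenetetrahydrofuran, configurations as in 20) | C=C1CO[C@@H]2/C=C(/C)[C@@H](O[Si](C)(C)C(C)(C)C)C/C=C(\C)/C[C@H](O)[C@@H]12
F3 | step 13 | 12-deoxo analogue of 21 (configurations as in 21) | C=C1CO[C@@H]2/C=C(/C)[C@@H](O[Si](C)(C)C(C)(C)C)C/C=C(\C)/C[C@@H](OC(=O)[C@@]3(C)O[C@H]3C)[C@@H]12
F0 | step 10 | none | none
F4 | step 14 | C8 trifluoromethanesulfonate of 20 | C=C1C(=O)O[C@@H]2/C=C(/C)[C@@H](O[Si](C)(C)C(C)(C)C)C/C=C(\C)/C[C@H](OS(=O)(=O)C(F)(F)F)[C@@H]12
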